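The constants give me one clock for this flask, and I hand it to you with the bench.

    D + J → L + E (k1 = 9.66 M⁻¹ s⁻¹)
    L ⇌ X (K2 = 6.49, k2 = 0.244 s⁻¹)
    L ⇌ Z (K3 = 2.95, k3 = 0.123 s⁻¹)

D 5.0 mM; J 12.5 mM (fed, over 1.0 s); time 20 s

- the reaction counts as stopped when no species that holds the D changes by six tenths of a point or more over the second half of the time
- run time (flask): 20 s

- at 20 s, what has stopped the reaction, if anything has (forward and back rates have come level / all of D has reacted / it is still moving / J has run out first)
- share of the D used up at 20 s
- X at 20 s, in percent of the D charged
- Z at 20 s, in percent of the D charged
- amount of X if the flask were left three thousand times as long, in percent of the D charged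

**In the flask.** J goes in quickly: the feed lasts 1.0 s, far shorter than the run of 20 s, so I count time from its middle. D is the limiting reagent, at 0.400 of the J charge; call this ratio r. With the whole J charge in, each D is taken at 0.121 s⁻¹. J falls by one for each D lost, so that rate drifts toward 0.0725 s⁻¹, not to nothing.

**The clock.** My clock is the first step's constant times the excess of J over D times the time since mid-feed, and here it reads 1.41. Let g be the exponential of minus the clock, 0.243. The share of D left is then (one minus r) times g, over one minus r times g.

**When you come.** This gives 16.2% of the D left at 20 s, against 37.7% at half that time. That is a fall of 22 percentage points, so this flask will still be moving. My reckoning stops at D.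

**Don't touch.** Leave the J charge alone. The clock runs on a difference, so with D and the time held, a given share added to J moves it by 1.67 times that share.

**The forecast.** It says it is still moving, “D is still falling, so the reaction is still moving”. It gives conversion 83.8% (82.5% to 85%), X 48.5% (46.5% to 50.5%), Z 23.6% (22.3% to 25%) and long-run X 62.2% (61.8% to 62.6%).

**The result.** In this flask, it is still moving: conversion is 83.8%, X 48.5%, Z 23.6%, and long-run X 62.2%. Half of that conversion stood by 5.47 s. There the clock reads 0.360, which leaves 58.1% of the D, so 41.9% is used, half of the final figure.

**Second flask.** With 20 mM of D, J becomes the limiting reagent, and the excess and the clock turn negative, at −1.41. With r now 1.60, the same rule leaves 44.2% of the D, so conversion is 55.8%. The simulated neighbour gives 55.8%, with 11% of its J left.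

(The numbers of this flask belong to no real substance; the run is a simulation.)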